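**Assumption:** the target has no stereocentre and no stereogenic double bond, so there is nothing to set or protect stereochemically; 1,13-dibromotridecane is taken as a catalogue compound.

## Retrosynthetic overview

- The last bonds made are the two C–OH bonds: each hydroxyl is put onto the only ring C–H of a bis(methoxy-methyl-quinone), the carbon β to the carbonyl that the methoxy group does not deactivate.
- The bis-quinone comes from oxidation of 1,13-bis(3,5-dimethoxy-4-methylphenyl)tridecane (arene hydroxylation, then oxidative loss of the para methoxy group), which leaves the surviving OMe next to the ring methyl.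
- The ring methyl groups come from a double directed ortho-metalation/methylation between the two methoxy groups.
- The C13 tether is attached one ring per step: Cu-catalysed coupling of 3,5-dimethoxyphenylmagnesium bromide with excess 1,13-dibromotridecane, then Kumada coupling of the resulting ω-aryl alkyl Grignard with 1-bromo-3,5-dimethoxybenzene.
- No ring is built: both six-membered carbocycles are bought as the aromatic starting material.

## Route

Step 1
Reactants: 1 1,13-dibromotridecane; 2 1-bromo-3,5-dimethoxybenzene
Product: 4 1-(13-bromotridecyl)-3,5-dimethoxybenzene, via aryl Grignard reagent 3 (not isolated)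
Conditions: 2, Mg (1.2 equiv), I2 (cat.), THF, reflux; then added slowly to 1 (3 equiv), Li2CuCl4 (3 mol %), THF, −10 °C → rt; excess 1 recovered
Reagents that add atoms: magnesium, [Mg] (carried in intermediate 3 only)
Why: Kochi-type copper-catalysed Csp2–Csp3 cross-coupling of an aryl Grignard with a primary alkyl bromide, in which slow addition to a three-fold excess of the dibromide holds the reaction at mono-coupling (the little doubly arylated material formed is compound 6 and is combined with the product of step 2); no stereocentre is formed.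

Step 2
Reactants: 4 1-(13-bromotridecyl)-3,5-dimethoxybenzene; 2 1-bromo-3,5-dimethoxybenzene
Product: 6 1,13-bis(3,5-dimethoxyphenyl)tridecane, via alkyl Grignard reagent 5 (not isolated)
Conditions: 4, Mg (1.5 equiv), I2 (cat.), THF, 50 °C; then 2 (1.2 equiv), NiCl2(dppp) (3 mol %), THF, 0 °C → reflux
Reagents that add atoms: magnesium, [Mg] (carried in intermediate 5 only)
Why: Kumada–Corriu coupling, in which the primary alkyl Grignard transmetalates onto the aryl–Ni(dppp) species and the chelating phosphine suppresses β-hydride elimination; no stereocentre is formed.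

Step 3
Reactants: 6 1,13-bis(3,5-dimethoxyphenyl)tridecane
Product: 8 1,13-bis(3,5-dimethoxy-4-methylphenyl)tridecane, via bis-aryllithium 7 (not isolated)
Conditions: n-BuLi (2.6 equiv), THF, 0 °C → rt, 2 h; then MeI (4 equiv), 0 °C → rt
Reagents that add atoms: n-butyllithium, [Li]CCCC (lithium carried in intermediate 7 only); iodomethane, CI
Why: Directed ortho-metalation, in which the C–H flanked by both methoxy groups is by far the most acidic ring position, so lithiation and methylation occur only there on each ring; no stereocentre is formed.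

Step 4
Reactants: 8 1,13-bis(3,5-dimethoxy-4-methylphenyl)tridecane
Product: 10 5,5'-(tridecane-1,13-diyl)bis(3-methoxy-2-methylcyclohexa-2,5-diene-1,4-dione), via bis-phenol 9 (not isolated)
Conditions: MeReO3 (10 mol %), 30% aq. H2O2 (10 equiv), AcOH, 40 °C
Reagents that add atoms: hydrogen peroxide, OO
Why: Methyltrioxorhenium-catalysed peroxide oxidation of a methoxyarene to a p-quinone, in which electrophilic oxygen transfer to the free ring position (ortho to one OMe, para to the other) gives phenol 9 and a second oxygen transfer at the para OMe-bearing carbon expels methanol, so the remaining OMe sits next to the ring methyl; no stereocentre is formed.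

Step 5
Reactants: 10 5,5'-(tridecane-1,13-diyl)bis(3-methoxy-2-methylcyclohexa-2,5-diene-1,4-dione)
Product: 12 3,3'-(tridecane-1,13-diyl)bis(2-hydroxy-5-methoxy-6-methylcyclohexa-2,5-diene-1,4-dione) (CNP0110425.0), via bis(N-oxide) Michael adduct 11 (not isolated)
Conditions: NMO (anhydrous, 2.5 equiv), 4 Å MS, MeCN/CH2Cl2, 0 °C → rt; then 1 M HCl work-up
Reagents that add atoms: N-methylmorpholine N-oxide, C[N+]1([O-])CCOCC1
Why: Proposed new method: oxygen-atom insertion into the quinone C–H bond by an amine N-oxide acting as a nucleophilic oxidant that carries its own leaving group — the N-oxide oxygen adds in a Michael sense to the only unsubstituted ring carbon (β to the carbonyl that is not part of the vinylogous ester), and adduct 11 then loses its now α-carbonyl C–H proton with N–O heterolysis (Kornblum-type), expelling N-methylmorpholine and giving the hydroxyquinone anion without an external oxidant, which as an anion resists further addition; the closest known reaction types are the Kornblum/Ganem N-oxide oxidation of alkyl halides, the Weitz–Scheffer nucleophilic epoxidation of quinones and vicarious nucleophilic hydroxylation of nitroarenes with hydroperoxide anions; no stereocentre remains in the product.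

## Compound list

1 | 1,13-dibromotridecane | BrCCCCCCCCCCCCCBr | starting material
2 | 1-bromo-3,5-dimethoxybenzene | COc1cc(Br)cc(OC)c1 | starting material
3 | 3,5-dimethoxyphenylmagnesium bromide | COc1cc([Mg]Br)cc(OC)c1 | intermediate
4 | 1-(13-bromotridecyl)-3,5-dimethoxybenzene | COc1cc(CCCCCCCCCCCCCBr)cc(OC)c1 | intermediate
5 | [13-(3,5-dimethoxyphenyl)tridecyl]magnesium bromide | COc1cc(CCCCCCCCCCCCC[Mg]Br)cc(OC)c1 | intermediate
6 | 1,13-bis(3,5-dimethoxyphenyl)tridecane | COc1cc(CCCCCCCCCCCCCc2cc(OC)cc(OC)c2)cc(OC)c1 | intermediate
7 | 1,13-bis(4-lithio-3,5-dimethoxyphenyl)tridecane | [Li]c1c(OC)cc(CCCCCCCCCCCCCc2cc(OC)c([Li])c(OC)c2)cc1OC | intermediate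
8 | 1,13-bis(3,5-dimethoxy-4-methylphenyl)tridecane | COc1cc(CCCCCCCCCCCCCc2cc(OC)c(C)c(OC)c2)cc(OC)c1C | intermediate
9 | 6,6'-(tridecane-1,13-diyl)bis(2,4-dimethoxy-3-methylphenol) | COc1cc(CCCCCCCCCCCCCc2cc(OC)c(C)c(OC)c2O)c(O)c(OC)c1C | intermediate
10 | 5,5'-(tridecane-1,13-diyl)bis(3-methoxy-2-methylcyclohexa-2,5-diene-1,4-dione) | COC1=C(C)C(=O)C=C(CCCCCCCCCCCCCC2=CC(=O)C(C)=C(OC)C2=O)C1=O | intermediate
11 | double Michael adduct of NMO with 10: each ring is a zwitterionic 4-oxidocyclohexadienone whose former C–H carbon carries H and a (4-methylmorpholin-4-ium-4-yl)oxy group (transient, mixture of stereoisomers) | COC1=C(C)C(=O)C(O[N+]2(C)CCOCC2)C(CCCCCCCCCCCCCC2=C([O-])C(OC)=C(C)C(=O)C2O[N+]2(C)CCOCC2)=C1[O-] | intermediate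
12 | 3,3'-(tridecane-1,13-diyl)bis(2-hydroxy-5-methoxy-6-methylcyclohexa-2,5-diene-1,4-dione) (CNP0110425.0) | COC1=C(C)C(=O)C(O)=C(CCCCCCCCCCCCCC2=C(O)C(=O)C(C)=C(OC)C2=O)C1=O | target

## Totals and risk

Total step count: 5. Longest linear sequence: 5 (2 → 4 → 6 → 8 → 10 → 12).

**Step 5 (the proposed new step).** The N-oxide may add too slowly, or adduct 11 may be drained by redox exchange with unreacted quinone. The fallback uses known chemistry, sets out from 10 and comes back at 12. Weitz–Scheffer epoxidation (30% H2O2, Na2CO3, aq. THF, 0 °C) attacks the same electrophilic C–H carbon and gives 1,1'-(tridecane-1,13-diyl)bis(3-methoxy-4-methyl-7-oxabicyclo[4.1.0]hept-3-ene-2,5-dione) F6, a mixture of diastereomers that does not matter. Base-induced opening of the epoxide by deprotonation at the epoxide C–H (DBU, CH2Cl2, rt, acidic work-up) leaves the oxygen on that carbon and delivers 12.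

**Step 4.** Direct arene-to-quinone oxidation may stop at the phenol, over-oxidise, or give poor mass balance when it has to succeed on both rings. The fallback sets out from 8 and comes back at 10. Thiolate mono-demethylation of each ring (NaSEt, DMF, 140 °C) gives 5,5'-(tridecane-1,13-diyl)bis(3-methoxy-2-methylphenol) F5; the phenoxide formed protects the second OMe of the same ring. Teuber oxidation with Fremy's salt (KH2PO4 buffer, acetone/water, or CH2Cl2/water and a phase-transfer salt) then oxidises the free para position of each phenol and gives 10 with the same regiochemistry.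

**Step 1.** The mono-coupling is statistical, and bromide 4 has to be separated from the excess dibromide. The fallback replaces cross-coupling by carbonyl addition and deoxygenation; it sets out from 2 and comes back at 6, so it also replaces step 2. Tridecanedioic acid (brassylic acid, bought) is converted by CDI and MeNH(OMe)·HCl into N1,N13-dimethoxy-N1,N13-dimethyltridecanediamide F1. Bromine–lithium exchange on 2 (n-BuLi, THF, −78 °C) gives 3,5-dimethoxyphenyllithium F2, which adds to both Weinreb amide groups of F1 without over-addition and gives 1,13-bis(3,5-dimethoxyphenyl)tridecane-1,13-dione F3. Wolff–Kishner reduction (N2H4·H2O, KOH, diethylene glycol, 130 → 200 °C) passes through 1,13-bis(3,5-dimethoxyphenyl)tridecane-1,13-dione dihydrazone F4 and gives 6.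

## Further compounds

F1 | step 1 | N1,N13-dimethoxy-N1,N13-dimethyltridecanediamide | CON(C)C(=O)CCCCCCCCCCCC(=O)N(C)OC
F2 | step 1 | 3,5-dimethoxyphenyllithium | [Li]c1cc(OC)cc(OC)c1
F3 | step 1 | 1,13-bis(3,5-dimethoxyphenyl)tridecane-1,13-dione | COc1cc(OC)cc(c1)C(=O)CCCCCCCCCCCC(=O)c1cc(OC)cc(OC)c1
F4 | step 1 | 1,13-bis(3,5-dimethoxyphenyl)tridecane-1,13-dione dihydrazone | COc1cc(OC)cc(c1)C(=NN)CCCCCCCCCCCC(=NN)c1cc(OC)cc(OC)c1
F5 | step 4 | 5,5'-(tridecane-1,13-diyl)bis(3-methoxy-2-methylphenol) | COc1cc(CCCCCCCCCCCCCc2cc(O)c(C)c(OC)c2)cc(O)c1C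
F6 | step 5 | 1,1'-(tridecane-1,13-diyl)bis(3-methoxy-4-methyl-7-oxabicyclo[4.1.0]hept-3-ene-2,5-dione) | COC1=C(C)C(=O)C2OC2(CCCCCCCCCCCCCC34OC3C(=O)C(C)=C(OC)C4=O)C1=O
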